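**Assumption:** the target has no stereocentre and its SMILES gives no configuration for the biaryl axis, so the achiral constitution as drawn is the goal and there is no enantiomer to select.

## Retrosynthetic overview

1. The last step is one hydrogenation that removes five benzyl ethers and saturates a 2H-chromene to the chroman.
2. The pyranone ring of the chroman-bound flavone (unit 1) is formed last of all rings, by palladium-catalysed carbonylative annulation of an aryl bromide with a 2-hydroxyacetophenone.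
3. The dimethylpyran ring comes from ortho-specific chromenylation of a biaryl phenol with 3-methylbut-2-enal.
4. Key disconnection: the biaryl bond between chroman C8 and apigenin C8. Both carbons sit ortho to oxygen and are innately nucleophilic. 4-Bromophenol is inverted into an O-iodanyl enolonium (phenoxenium equivalent) and attacked by the C8–H of tri-O-benzylapigenin.
5. Ring order: apigenin flavone (unit 2, bought intact) → biaryl → pyran ring → second flavone pyranone. Bromine is the placeholder for unit 1.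

## Route

Step 1
Reactants: 1 apigenin; 2 benzyl bromide
Product: 3 5,7-bis(benzyloxy)-2-[4-(benzyloxy)phenyl]-4H-chromen-4-one (tri-O-benzylapigenin)
Conditions: BnBr (4.5 equiv), K2CO3, Bu4NI (cat.), DMF, 80 °C
Reagents that add atoms: benzyl bromide, BrCc1ccccc1
Why: Williamson etherification; the 7- and 4'-phenoxides alkylate readily and the hydrogen-bonded 5-OH follows with excess benzyl bromide in hot DMF, so no free phenol of the flavone remains to be oxidised in step 2 and the 5-alkoxy group later steers attack to C8; no stereocentre is formed.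

Step 2
Reactants: 3 tri-O-benzylapigenin; 4 4-bromophenol
Product: 6 5,7-bis(benzyloxy)-2-[4-(benzyloxy)phenyl]-8-(5-bromo-2-hydroxyphenyl)-4H-chromen-4-one, via aryloxyiodane 5 (not isolated)
Conditions: 3 (2 equiv), PhI(OCOCF3)2 (1.1 equiv, slow addition), (CF3)2CHOH–CH2Cl2, −20 → 0 °C
Reagents that add atoms: none
Why: Proposed new method: ligand exchange of phenol 4 on trivalent iodine gives the O-iodanyl species 5, an aryl enolonium (phenoxenium equivalent) whose ortho carbon is electrophilic; in the ionising, non-nucleophilic fluoroalcohol the most nucleophilic C–H of 3 (C8, flanked by the ring oxygen and the 7-benzyloxy group, the site where 5,7-dialkoxyflavones are halogenated) attacks that ortho carbon rather than the bromine-bearing para carbon, iodobenzene leaves, and tautomerisation of the dienone restores the phenol; the closest known reaction type is the hypervalent-iodine-mediated oxidative phenol–arene cross-coupling in fluoroalcohols, so far shown mainly for alkyl- or alkoxy-substituted phenols with simple polyalkoxyarenes; no stereocentre is formed.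

Step 3
Reactants: 6 biaryl bromophenol; 7 3-methylbut-2-enal
Product: 10 5,7-bis(benzyloxy)-2-[4-(benzyloxy)phenyl]-8-(6-bromo-2,2-dimethyl-2H-chromen-8-yl)-4H-chromen-4-one, via benzodioxaborin 8 (not isolated), via ortho-quinone methide 9 (not isolated)
Conditions: 3-methylbut-2-enal (3 equiv), PhB(OH)2 (1.2 equiv), AcOH, toluene, reflux (Dean–Stark)
Reagents that add atoms: 3-methylbut-2-enal, CC(C)=CC=O
Why: Phenylboronic-acid-templated ortho-specific chromenylation (ortho-hydroxyalkylation to 8, thermal loss of the boron unit to ortho-quinone methide 9, oxa-6π electrocyclisation); the boronate ties the phenol oxygen to the enal so that only the single free ortho carbon of 6 reacts and the electron-rich flavone ring A is left alone; the stereocentre of 8 is racemic and disappears, and the product has none.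

Step 4
Reactants: 11 1-(2,4,6-trihydroxyphenyl)ethan-1-one; 2 benzyl bromide
Product: 12 1-[2,4-bis(benzyloxy)-6-hydroxyphenyl]ethan-1-one
Conditions: BnBr (2.1 equiv), K2CO3, DMF, rt
Reagents that add atoms: benzyl bromide, BrCc1ccccc1
Why: Williamson etherification; the hydroxyl hydrogen-bonded to the acetyl group is the least nucleophilic, so two equivalents of benzyl bromide leave exactly that hydroxyl free for the annulation; no stereocentre is formed.

Step 5
Reactants: 10 bromochromene; 12 dibenzyl hydroxyacetophenone; 13 carbon monoxide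
Product: 16 5,7-bis(benzyloxy)-8-{6-[5,7-bis(benzyloxy)-4-oxo-4H-chromen-2-yl]-2,2-dimethyl-2H-chromen-8-yl}-2-[4-(benzyloxy)phenyl]-4H-chromen-4-one, via aryl ester 14 (not isolated), via 1,3-diketone 15 (not isolated)
Conditions: CO (10 bar), Pd(OAc)2 (3 mol%), 1,4-bis(diphenylphosphino)butane (6 mol%), DBU (3 equiv), DMSO, 120 °C
Reagents that add atoms: carbon monoxide, [C-]#[O+]
Why: Palladium-catalysed carbonylative flavone annulation; zerovalent palladium inserts into the unhindered C6–Br bond, CO insertion and acylation of the phenoxide of 12 give ester 14, DBU drives the Baker–Venkataraman acyl shift to diketone 15 and its cyclodehydration to the pyranone, while the existing chromone, the chromene and the benzyl ethers are inert; no stereocentre is formed.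

Step 6
Reactants: 16 pentabenzyl chromene biflavone
Product: 17 8-[6-(5,7-dihydroxy-4-oxo-4H-chromen-2-yl)-2,2-dimethyl-3,4-dihydro-2H-chromen-8-yl]-5,7-dihydroxy-2-(4-hydroxyphenyl)-4H-chromen-4-one (CNP0127025.0)
Conditions: H2 (1 atm), 10% Pd/C, THF–MeOH, rt
Reagents that add atoms: none
Why: Heterogeneous hydrogenolysis and hydrogenation in one operation; the five O-benzyl groups are cleaved to toluene and the styrene-type C3=C4 bond of the chromene is saturated to the chroman, while the vinylogous-ester C2=C3 bonds of both flavones survive at 1 atm and room temperature; the product has no stereocentre.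

## Compound list

1 | apigenin, 5,7-dihydroxy-2-(4-hydroxyphenyl)-4H-chromen-4-one | O=c1cc(-c2ccc(O)cc2)oc2cc(O)cc(O)c12 | starting material
2 | benzyl bromide | BrCc1ccccc1 | starting material
3 | 5,7-bis(benzyloxy)-2-[4-(benzyloxy)phenyl]-4H-chromen-4-one | O=c1cc(-c2ccc(OCc3ccccc3)cc2)oc2cc(OCc3ccccc3)cc(OCc3ccccc3)c12 | intermediate
4 | 4-bromophenol | Oc1ccc(Br)cc1 | starting material
5 | (4-bromophenoxy)(phenyl)-λ3-iodanyl trifluoroacetate, formed in the flask | O=C(O[I](Oc1ccc(Br)cc1)c1ccccc1)C(F)(F)F | intermediate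
6 | 5,7-bis(benzyloxy)-2-[4-(benzyloxy)phenyl]-8-(5-bromo-2-hydroxyphenyl)-4H-chromen-4-one | O=c1cc(-c2ccc(OCc3ccccc3)cc2)oc2c(-c3cc(Br)ccc3O)c(OCc3ccccc3)cc(OCc3ccccc3)c12 | intermediate
7 | 3-methylbut-2-enal | CC(C)=CC=O | starting material
8 | 5,7-bis(benzyloxy)-2-[4-(benzyloxy)phenyl]-8-[6-bromo-4-(2-methylprop-1-en-1-yl)-2-phenyl-4H-1,3,2-benzodioxaborinin-8-yl]-4H-chromen-4-one, racemic, formed in the flask | CC(C)=CC1OB(c2ccccc2)Oc2c(-c3c(OCc4ccccc4)cc(OCc4ccccc4)c4c(=O)cc(-c5ccc(OCc6ccccc6)cc5)oc34)cc(Br)cc21 | intermediate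
9 | 5,7-bis(benzyloxy)-2-[4-(benzyloxy)phenyl]-8-[3-bromo-5-(3-methylbut-2-en-1-ylidene)-6-oxocyclohexa-1,3-dien-1-yl]-4H-chromen-4-one, exocyclic alkene geometry not fixed, formed in the flask | CC(C)=CC=C1C=C(Br)C=C(c2c(OCc3ccccc3)cc(OCc3ccccc3)c3c(=O)cc(-c4ccc(OCc5ccccc5)cc4)oc23)C1=O | intermediate
10 | 5,7-bis(benzyloxy)-2-[4-(benzyloxy)phenyl]-8-(6-bromo-2,2-dimethyl-2H-chromen-8-yl)-4H-chromen-4-one | CC1(C)C=Cc2cc(Br)cc(-c3c(OCc4ccccc4)cc(OCc4ccccc4)c4c(=O)cc(-c5ccc(OCc6ccccc6)cc5)oc34)c2O1 | intermediate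
11 | 1-(2,4,6-trihydroxyphenyl)ethan-1-one | CC(=O)c1c(O)cc(O)cc1O | starting material
12 | 1-[2,4-bis(benzyloxy)-6-hydroxyphenyl]ethan-1-one | CC(=O)c1c(O)cc(OCc2ccccc2)cc1OCc1ccccc1 | intermediate
13 | carbon monoxide | [C-]#[O+] | starting material
14 | 2-acetyl-3,5-bis(benzyloxy)phenyl 8-{5,7-bis(benzyloxy)-2-[4-(benzyloxy)phenyl]-4-oxo-4H-chromen-8-yl}-2,2-dimethyl-2H-chromene-6-carboxylate, formed in the flask | CC(=O)c1c(OC(=O)c2cc3c(c(-c4c(OCc5ccccc5)cc(OCc5ccccc5)c5c(=O)cc(-c6ccc(OCc7ccccc7)cc6)oc45)c2)OC(C)(C)C=C3)cc(OCc2ccccc2)cc1OCc1ccccc1 | intermediate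
15 | 1-[2,4-bis(benzyloxy)-6-hydroxyphenyl]-3-(8-{5,7-bis(benzyloxy)-2-[4-(benzyloxy)phenyl]-4-oxo-4H-chromen-8-yl}-2,2-dimethyl-2H-chromen-6-yl)propane-1,3-dione, formed in the flask | O=C(CC(=O)c1cc2c(c(-c3c(OCc4ccccc4)cc(OCc4ccccc4)c4c(=O)cc(-c5ccc(OCc6ccccc6)cc5)oc34)c1)OC(C)(C)C=C2)c1c(O)cc(OCc2ccccc2)cc1OCc1ccccc1 | intermediate
16 | 5,7-bis(benzyloxy)-8-{6-[5,7-bis(benzyloxy)-4-oxo-4H-chromen-2-yl]-2,2-dimethyl-2H-chromen-8-yl}-2-[4-(benzyloxy)phenyl]-4H-chromen-4-one | CC1(C)C=Cc2cc(-c3cc(=O)c4c(OCc5ccccc5)cc(OCc5ccccc5)cc4o3)cc(-c3c(OCc4ccccc4)cc(OCc4ccccc4)c4c(=O)cc(-c5ccc(OCc6ccccc6)cc5)oc34)c2O1 | intermediate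
17 | 8-[6-(5,7-dihydroxy-4-oxo-4H-chromen-2-yl)-2,2-dimethyl-3,4-dihydro-2H-chromen-8-yl]-5,7-dihydroxy-2-(4-hydroxyphenyl)-4H-chromen-4-one | CC1(C)CCc2cc(-c3cc(=O)c4c(O)cc(O)cc4o3)cc(-c3c(O)cc(O)c4c(=O)cc(-c5ccc(O)cc5)oc34)c2O1 | target

## Step count and risks

Total step count: 6. Longest linear sequence: 5 (steps 1, 2, 3, 5, 6, from apigenin); step 4 is a one-step side branch.

The three steps most likely to fail:

**Step 2 (biaryl coupling).** The phenol carries bromine rather than a donor, so para attack, over-oxidation or simple recovery of 3 may dominate. The fallback sets out from 3 and uses a pre-formed electrophile in place of the iodane. Commercial 2-amino-4-bromophenol is diazotised (NaNO2, aq. HCl, 0 °C, then NaHCO3) to the ortho-quinone diazide 4-bromo-6-diazocyclohexa-2,4-dien-1-one F1. F1 is added slowly to 3 (2 equiv) and Rh2(OAc)4 (2 mol%) in 1,2-dichloroethane at 60 °C. The dirhodium quinoid carbene is electrophilic only at the former diazo carbon (α to C=O), so C8 of 3 attacks there, dinitrogen is lost and tautomerisation gives 6, where the route is rejoined.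

**Step 3 (chromene annulation).** The ortho carbon of 6 is hindered and deactivated by bromine, so the boronate-templated addition to the enal may be too slow. The fallback sets out from 6, which is O-alkylated with 3-chloro-3-methylbut-1-yne (K2CO3, KI, CuI cat., acetone, reflux) to the propargyl ether 5,7-bis(benzyloxy)-2-[4-(benzyloxy)phenyl]-8-{5-bromo-2-[(2-methylbut-3-yn-2-yl)oxy]phenyl}-4H-chromen-4-one F2. Heating F2 in N,N-diethylaniline at 190 °C brings about propargyl Claisen rearrangement to the only free ortho carbon, 1,5-hydrogen shift and oxa-6π closure, which returns the route to 10.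

**Step 5 (carbonylative flavone annulation).** The one-pot sequence may stall at the ester or the diketone with the hindered, doubly ortho-substituted acetophenone 12. The fallback sets out from 10, which is methoxycarbonylated (Pd(OAc)2, 4,5-bis(diphenylphosphino)-9,9-dimethylxanthene, CO 1 atm, MeOH, Et3N, 80 °C) to methyl 8-{5,7-bis(benzyloxy)-2-[4-(benzyloxy)phenyl]-4-oxo-4H-chromen-8-yl}-2,2-dimethyl-2H-chromene-6-carboxylate F3. Crossed Claisen condensation of F3 with the dilithium salt of 12 (LiN(SiMe3)2, 3 equiv, THF, −78 → 0 °C) gives diketone 15, isolated this time. TsOH·H2O in toluene at 80 °C dehydrates 15 to 16, where the route is rejoined.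

## Further compounds

F1 | step 2 | 4-bromo-6-diazocyclohexa-2,4-dien-1-one | [N-]=[N+]=C1C=C(Br)C=CC1=O
F2 | step 3 | 5,7-bis(benzyloxy)-2-[4-(benzyloxy)phenyl]-8-{5-bromo-2-[(2-methylbut-3-yn-2-yl)oxy]phenyl}-4H-chromen-4-one | C#CC(C)(C)Oc1ccc(Br)cc1-c1c(OCc2ccccc2)cc(OCc2ccccc2)c2c(=O)cc(-c3ccc(OCc4ccccc4)cc3)oc12
F3 | step 5 | methyl 8-{5,7-bis(benzyloxy)-2-[4-(benzyloxy)phenyl]-4-oxo-4H-chromen-8-yl}-2,2-dimethyl-2H-chromene-6-carboxylate | COC(=O)c1cc2c(c(-c3c(OCc4ccccc4)cc(OCc4ccccc4)c4c(=O)cc(-c5ccc(OCc6ccccc6)cc5)oc34)c1)OC(C)(C)C=C2
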